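The rate constants belong to no real substance; the run is a simulation.

A one-step world rewards heat, but this scheme splits the intermediate three ways, and one of its partners has to arrive through the gas.

    starting material → intermediate (k1 = 1.0 h⁻¹, Ea1 = 88.0 kJ mol⁻¹)
    first nucleophile + intermediate → target (k2 = 49 M⁻¹ h⁻¹, Ea2 = 62.0 kJ mol⁻¹)
    second nucleophile + intermediate → other capture product (k3 = 2.4 M⁻¹ h⁻¹, Ea3 = 54.0 kJ mol⁻¹)
    intermediate → solvolysis product (k4 = 14 h⁻¹, Ea4 = 89.0 kJ mol⁻¹)
    first nucleophile → decomposition product (k5 = 2.4 × 10⁻⁴ h⁻¹, Ea5 = 104 kJ mol⁻¹)
    gas ⇌ first nucleophile, rate k6*(csat - [first nucleophile]) (k6 = 3.3 h⁻¹, csat = 200 mM)
    (constants at 25 °C)

in all of them: starting material 2.0 M; second nucleophile 1.50 equiv; gas 200 mM (held); time 4.0 h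
- north: temperature 25 °C
- south-east: temperature 55 °C
- south-west: temperature 85 °C

- at the start none of first nucleophile is dissolved
- the constants hold at 25 °C; other temperatures follow from the activation energies

1. which flask leads in amount of target, in percent of the starting material charged ("all alike" within 1.5 percentage points) (north / south-east / south-west / all alike)
2. how much target is there at the end, in percent of the starting material charged: north
3. how much target is there at the end, in percent of the starting material charged: south-east
4. how much target is there at the end, in percent of the starting material charged: south-west

I divided the rate of capture by the first nucleophile by the summed rates of the intermediate's three exits, so that time dropped out. With [first nucleophile] at its saturation value 200 mM and [second nucleophile] at its charge 3.00 M, north gave 31.6 %, and I called this the capture share, the selectivity of the intermediate's branching toward the target.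

But dissolved first nucleophile starts at zero. Weighting its filling curve by the moment each starting material molecule reacts gives a second ratio of rates: transfer coefficient over transfer coefficient plus the rate constant of step 1. This readiness was 0.767 in north. Their product was my estimate for target: 24.3 % in north.

South-east had share 18.5 % and readiness 0.114, giving 2.10 %. South-west had 9.72 % and 0.00855, giving 0.0831 %.

Then I turned the question round. For a hotter flask to lead, its product must exceed north's, so at least one factor must rise with temperature. Neither did: the share fell and the readiness fell. My product for south-west stood 292 times short of my product for north, and my choice was north. The readiness took the filling as undisturbed by capture, yet at full share and with the whole charge of starting material reacting, north's target would draw 0.632 M h⁻¹, nearly all of the gas entry into a solution empty of first nucleophile, 0.660 M h⁻¹, so I took my north figure as a high one.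

The forecast put north ahead with 22 %, 1.8 % and 0.07 %, on the grounds that “Heating speeds intermediate formation and solvolysis far more than gas uptake”.

The simulation put north ahead, with 20.9 % there, 1.70 % in south-east and 0.0758 % in south-west. At 4.00 h north still held 1.8 % of its starting material, which at the capture share of 31.6 % is worth 0.579 % of the charge; at 40.0 h north's target stood at 21.5 %. South-east held 0 %, and its target stayed at 1.70 %. South-west's target did not move, but its decomposition product climbed from 0.186 M at 4.00 h to 1.99 M at 40.0 h.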